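At the solubility 0.058 M, the dimer step would use dissolved starting material 8.08 times as fast as the ring step, so what you need to watch is how low [starting material] stays.

    solid substrate ⇌ starting material, rate k1*(cs1 - [starting material]) while solid is left; crystals form when [starting material] > cs1 (cs1 = 0.058 M, k1 = 3.42 × 10⁻⁴ s⁻¹)
    2 starting material → open dimer (k2 = 0.00919 M⁻¹ s⁻¹)
    starting material → ring (k3 = 1.32 × 10⁻⁴ s⁻¹)

solid substrate 0.10 M; time 2.0 d

- which holds at 2.0 d: what has brought the reaction to rest, or that it has not come to rest (for what has run out or reacted, a solid counts together with what of it has only dissolved) (it is still moving / forward and back rates have come level / all of the solid substrate has reacted)
- the ring standing at 2.0 d, as a percentage of the solid substrate charged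
- the open dimer standing at 2.0 d, as a percentage of the solid substrate charged
- amount of ring if the flask were left three thousand times as long, in percent of the solid substrate charged

- a species is counted by the solid substrate in it: one open dimer counts as two
- a doubled species enters its step squared and goes two at a time
- given per volume of solution although it is solid: solid substrate
- at the start none of the solid substrate is in solution
- what has only dissolved of solid substrate counts as not reacted
- the reaction counts as stopped when no species that holds the solid substrate changes by six tenths of a point or more over the second half of the time
- run time (flask): 2.0 d

1. The quantity. The ring step uses starting material in proportion to [starting material], the dimer step in proportion to its square, and two go at each turn. So you find both using it equally at 0.00718 M, the crossover concentration: the ring constant over twice the dimer constant. At any [starting material], the ring share (the selectivity) is the crossover concentration divided by the sum of itself and [starting material].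

2. The level. While solid stands, dissolution feeds what the two steps use, and that balance puts [starting material] near 0.0224 M. This lies above the crossover concentration, so the ring share is 24.3%. I let this level stand from the first moment.

3. Turning the time. The ring step's half-life is 0.0608 d, and the asked time holds 32.9 of these. Neither step runs back, so by hand a longer run adds no ring.

4. Turning the charge. The charge above the level passes at that share. The last 0.0224 M has no feed, and its ring share rises as it falls. Summed, it gives the crossover concentration times the natural logarithm of one plus level over crossover, 0.0102 M of ring. That part stays put while the other grows with the charge, so by hand a smaller charge raises the ring percentage. For this flask I reckon 29.0% ring.

The forecast gives all of the solid substrate has reacted, ring 30%, open dimer 70% and 30% of ring at the long time, holding that “Both steps are irreversible, so longer times change nothing”. Its ring lies 1.00 percentage point above mine.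

The simulation of the flask gives all of the solid substrate has reacted, ring 30.0%, open dimer 70.0%, and 30.0% of ring at the long time, as the forecast said. At 0.0409 d, starting material in the flask is made, each step taken net, 1.04 times as fast as it is used. Now put the crossover concentration to work on the neighbour flask, charged with 0.040 M of solid substrate: the same share and tail give 36.1% ring. The neighbour flask stands at 38.3% ring and 61.7% open dimer.

All constants are invented, and the outcome is calculated.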